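**Early times.** At early times both mirror images meet the same partner and the same single-handed catalyst. I take each to fall first order in itself, with a common time-dependent factor, so their logarithmic losses keep a constant ratio whatever the partner does. Call E = ln(c(left-handed substrate) at start / c(left-handed substrate) now) the exposure. The last summer reading gives 15.4: this is s, the exposure divided by the same logarithm for the right-handed substrate, the selectivity factor. It is a reading, with the scatter of its readings. The right-handed substrate therefore needs E/s, a small correction to its charge, and I compute nothing else for it.

common to all: left-handed substrate 0.22 M; right-handed substrate 0.22 M; catalyst 0.31 mM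
- dawn: partner 0.27 M; protic impurity 0.22 M; run made earlier
- midnight: partner 0.53 M; protic impurity 0.22 M; run made earlier
- summer: partner 0.83 M; protic impurity 0.22 M; run made earlier
- cedar: partner 0.330 M; protic impurity 0.220 M; time 10 min
- birch: partner 0.990 M; protic impurity 0.220 M; time 10 min

| run | time / min | left-handed product / % | right-handed substrate / % | left-handed substrate / % | right-handed product / % |
|---|---|---|---|---|---|
| dawn | 1.33 | 6.7 | 49.6 | 43.2 | 2.8 |
| dawn | 3.00 | 13.8 | 48.8 | 35.7 | 2.1 |
| dawn | 4.00 | 13.0 | 49.0 | 37.3 | 0 |
| dawn | 6.00 | 16.4 | 49.2 | 33.4 | 0.8 |
| dawn | 8.00 | 19.8 | 48.6 | 31.0 | 3.2 |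
| midnight | 0.667 | 8.4 | 48.6 | 44.2 | 0 |
| midnight | 2.00 | 17.9 | 49.1 | 32.6 | 0.9 |
| midnight | 3.00 | 21.6 | 49.9 | 28.3 | 3.5 |
| midnight | 5.00 | 28.6 | 44.9 | 23.7 | 4.5 |
| midnight | 8.00 | 30.7 | 45.6 | 17.9 | 4.4 |
| summer | 0.500 | 9.6 | 50.6 | 40.5 | 2.5 |
| summer | 1.00 | 13.9 | 45.9 | 34.1 | 1.7 |
| summer | 2.00 | 23.2 | 47.6 | 25.0 | 1.4 |
| summer | 4.00 | 34.2 | 46.2 | 14.6 | 2.7 |
| summer | 8.00 | 41.7 | 44.0 | 7.0 | 6.0 |

(readings scatter by 1 percentage point)

1. which of these there is most of at the end, counted by the substrate in it, cedar (left-handed substrate / left-handed product / right-handed product / right-handed substrate)
2. which of these there is most of at the end, counted by the substrate in it, birch (left-handed substrate / left-handed product / right-handed product / right-handed substrate)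
3. final amount of the leader among these, as a percentage of the left-handed substrate and right-handed substrate together charged, in cedar
4. final amount of the leader among these, as a percentage of the left-handed substrate and right-handed substrate together charged, in birch

- catalyst is single-handed; left-handed substrate and right-handed substrate are mirror images of each other, charged as a racemate, each of them at the stated concentration

**Bench rule.** The bench rule takes free partner as constant, pseudo-first-order, so that E at one time scales with partner charge. Summer reads 1.97 at 8.00 min. Scaled to dawn this gives 0.640, but dawn reads 0.478, which is less. Nor is E proportional to time: summer's E per minute reads 0.421 min⁻¹ at 0.500 min and 0.246 min⁻¹ at 8.00 min, which is less, so I scale with charge but not with time.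

**The border.** Impurity over partner is 0.265 in summer and 0.815 at dawn. Birch has 0.222, below summer, so I scale there. Cedar has 0.667, between midnight and dawn, so I interpolate E on partner charge instead.

**My reckoning.** I carry summer on to 10 min along the slope of its last two readings, which gives E = 2.33. Birch, scaled from that by partner charge at the same time, gets E = 2.78, so left-handed product is 46.9% and right-handed substrate 41.7%; left-handed product leads. Cedar gets E = 0.605, so right-handed substrate is 48.1% and leads left-handed product at 22.7%. That exposure is taken at the time of the last readings, but midnight's larger one would still leave 46.8% against 32.1%.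

**The forecast.** The forecast says right-handed substrate at 48% in cedar and left-handed product at 47% in birch, holding that the right-handed substrate “reacts about 15 times slower than the left”.

**The result.** Cedar ends with right-handed substrate at 48.0%, and birch with left-handed product at 47.0%. Free partner in cedar stands at 11% of its charge after 10.0 min. Put to use on birch's computed left-handed substrate, 2.97%, s gives right-handed substrate 41.6%; the computed value is 41.4%.

    partner + catalyst + left-handed substrate → catalyst + left-handed product (k = 1800 M⁻² min⁻¹)
    partner ⇌ dormant form (K = 0.580, k = 0.0500 min⁻¹)
    partner + catalyst + right-handed substrate → catalyst + right-handed product (k = 120 M⁻² min⁻¹)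
    partner + protic impurity → quenched reagent (k = 1.10 M⁻¹ min⁻¹)

**A neighbour.** Cedar's recipe with 0.83 M of partner is summer's charge run to 10 min, so E = 2.33 as carried on above, and s gives right-handed substrate 43.0%. The computed flask holds 43.2% of it, with left-handed substrate at 5.55%.

The readings stem from a simulated flask for substances that don't exist; the scatter is artificial.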